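**Plan**

1. Cuts: the C3=C4 double bond is taken back to a chroman; the side chain is cut at C2'–C3' (sp3–sp2) into a 2-vinylchroman and an E-iodoalkene carrying ring A; the pyran is cut at O1–C2.
2. Enabling feature: O1–C2 ends at the quaternary C2, which bears a methyl group and the two-carbon arm C1'–C2' and is tied to the arene through C3–C4. C2, C1' and C2' therefore map onto the substituted end of a methyl-substituted allyl unit that the phenol oxygen can reach in a six-membered closure.
3. Chroman half: 2,5-dihydroxybenzaldehyde is differentiated at its two oxygens, extended to an (E)-allylic methyl carbonate with the ortho phenol free, and cyclised by palladium to the 2-methyl-2-vinylchroman, the only ring made in the route.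
4. Ring A half: racemic α-ionone is resolved, reduced at the enone C=C, converted into the terminal alkyne and methylaluminated/iodinated to the E-iodoalkene.
5. Union and finish: hydroboration of the vinyl group and Suzuki coupling, then C3–C4 dehydrogenation and desilylation.
6. Stereochemistry: C2 comes from the chiral ligand in the cyclisation, the ring A centre from the resolution, and the trisubstituted alkene from syn-carbometalation carried through with retention.

Key step: step 8

Assumption 1: the ligand enantiomer is chosen to deliver the (R)-vinylchroman from the E-carbonate.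

Assumption 2: the carbazate of menthol is the classical resolving agent for α-ionone, and the enantiomer used is selected to crystallise with (S)-α-ionone.

**Route**

Step 1
Reactants: 1 2,5-dihydroxybenzaldehyde
Product: 2 2-hydroxy-5-(triisopropylsilyloxy)benzaldehyde
Conditions: i-Pr3SiCl (1.05 equiv), imidazole, CH2Cl2, 0 °C
Reagents that add atoms: triisopropylsilyl chloride, CC(C)[Si](Cl)(C(C)C)C(C)C
Why: Chemoselective silyl ether formation, since the 2-hydroxyl is locked in an intramolecular hydrogen bond to the formyl group and flanked by it, so the bulky silyl chloride should react only at the free 5-hydroxyl.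

Step 2
Reactants: 2 2-hydroxy-5-(triisopropylsilyloxy)benzaldehyde
Product: 3 2-formyl-4-(triisopropylsilyloxy)phenyl pivalate
Conditions: t-BuCOCl, Et3N, DMAP (cat.), CH2Cl2, 0 °C to rt
Reagents that add atoms: pivaloyl chloride, CC(C)(C)C(Cl)=O
Why: DMAP-catalysed esterification of the remaining phenol gives a hindered aryl ester that should tolerate ylides and phosphonate anions and is later removed by the same hydride that reduces the chain ester.

Step 3
Reactants: 3 2-formyl-4-(triisopropylsilyloxy)phenyl pivalate
Product: 4 2-[(1E)-3-oxobut-1-en-1-yl]-4-(triisopropylsilyloxy)phenyl pivalate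
Conditions: Ph3P=CHCOCH3, toluene, 80 °C
Reagents that add atoms: 1-(triphenylphosphoranylidene)propan-2-one, CC(=O)C=P(c1ccccc1)(c1ccccc1)c1ccccc1
Why: Wittig olefination with a stabilised ylide under neutral conditions should give the E-enone without exposing the aryl silyl ether or the aryl ester to base.

Step 4
Reactants: 4 2-[(1E)-3-oxobut-1-en-1-yl]-4-(triisopropylsilyloxy)phenyl pivalate
Product: 5 2-(3-oxobutyl)-4-(triisopropylsilyloxy)phenyl pivalate
Conditions: H2 (1 atm), Pd/C (5%), EtOAc, rt
Reagents that add atoms: none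
Why: Heterogeneous catalytic hydrogenation saturates the conjugated styrenyl C=C far faster than it touches the ketone, the aryl ester or the aryl silyl ether.

Step 5
Reactants: 5 2-(3-oxobutyl)-4-(triisopropylsilyloxy)phenyl pivalate
Product: 6 ethyl (2E)-3-methyl-5-[2-(pivaloyloxy)-5-(triisopropylsilyloxy)phenyl]pent-2-enoate
Conditions: (EtO)2P(O)CH2CO2Et, NaH, THF, 0 to 50 °C; chromatographic removal of the minor Z-isomer
Reagents that add atoms: triethyl phosphonoacetate, CCOC(=O)CP(=O)(OCC)OCC
Why: Horner–Wadsworth–Emmons olefination of the methyl ketone should favour the E-enoate, with the ester trans to the larger arylethyl group, and the minor Z-isomer is removed here because geometric purity governs the key step.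

Step 6
Reactants: 6 ethyl (2E)-3-methyl-5-[2-(pivaloyloxy)-5-(triisopropylsilyloxy)phenyl]pent-2-enoate
Product: 7 2-[(3E)-5-hydroxy-3-methylpent-3-en-1-yl]-4-(triisopropylsilyloxy)phenol
Conditions: i-Bu2AlH (5 equiv), CH2Cl2, −78 to 0 °C; Rochelle salt work-up
Reagents that add atoms: none
Why: Hydride reduction with i-Bu2AlH converts the conjugated ester into the allylic alcohol by 1,2-reduction without touching the alkene and, in the same operation, cleaves the aryl pivalate to free the phenol.

Step 7
Reactants: 7 2-[(3E)-5-hydroxy-3-methylpent-3-en-1-yl]-4-(triisopropylsilyloxy)phenol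
Product: 8 (2E)-5-[2-hydroxy-5-(triisopropylsilyloxy)phenyl]-3-methylpent-2-en-1-yl methyl carbonate
Conditions: ClCO2CH3 (1.05 equiv), pyridine, CH2Cl2, −30 °C
Reagents that add atoms: methyl chloroformate, COC(Cl)=O
Why: Chemoselective carbonate formation, since with pyridine as the only base the phenol stays un-ionised and the N-methoxycarbonylpyridinium ion should acylate the unhindered primary allylic hydroxyl in preference to the ortho-substituted phenol.

Step 8
Reactants: 8 (2E)-5-[2-hydroxy-5-(triisopropylsilyloxy)phenyl]-3-methylpent-2-en-1-yl methyl carbonate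
Product: 9 (2R)-2-ethenyl-2-methyl-6-(triisopropylsilyloxy)chroman
Conditions: Pd2(dba)3·CHCl3 (2 mol%), N,N'-(trans-cyclohexane-1,2-diyl)bis[2-(diphenylphosphino)benzamide] (6 mol%, its enantiomer chosen for (R)-9), AcOH (1 equiv), CH2Cl2 (0.05 M), rt
Reagents that add atoms: none
Why: Zerovalent palladium ionises the allylic carbonate with loss of CO2 and methoxide to a π-allyl complex held in the chiral pocket of the bisphosphine, and the tethered phenol oxygen then attacks the methyl-bearing terminus anti to the metal; this is an intramolecular Tsuji–Trost O-allylation, the closest known reaction type being asymmetric allylic etherification of phenols to 2-vinylchromans. The dihydropyran ring closes in a 6-exo mode, leaving the other two allyl carbons outside the ring as the vinyl group. The quaternary stereocentre C2 is set by the ligand: the two diastereomeric complexes should interconvert through a σ-allyl at the unsubstituted CH2 terminus faster than they cyclise, helped by acetic acid, which keeps the phenol protonated and slows ring closure, so the faster-cyclising complex funnels the material to the (R)-chroman. Regioselectivity for the branched terminus is needed and is secured by the tether, since attack at the CH2 end would require an eight-membered ring. Enantioselectivity also depends on the geometric purity of the E-alkene, which fixes the arrangement of the allyl substituents, and this is secured by removing the Z-ester at the stage of 6.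

Step 9
Reactants: 10 menthyl chloroformate
Product: 11 menthyl carbazate
Conditions: N2H4·H2O (4 equiv), Et2O, 0 °C to rt
Reagents that add atoms: hydrazine monohydrate, NN.O
Why: Acyl substitution of the chloroformate by excess hydrazine gives the carbazate, and the menthyl stereocentres are not involved.

Step 10
Reactants: 11 menthyl carbazate (enantiomer as required to crystallise the (S)-ionone derivative); 12 racemic α-ionone
Product: 13 menthyl 2-{(2E,3E)-4-[(1S)-2,6,6-trimethylcyclohex-2-en-1-yl]but-3-en-2-ylidene}hydrazine-1-carboxylate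
Conditions: NaOAc, AcOH (cat.), EtOH, reflux; fractional crystallisation from EtOH to constant rotation
Reagents that add atoms: none
Why: Condensation of the carbazate with the ketone gives two diastereomeric acylhydrazones, and fractional crystallisation (classical resolution through covalent diastereomers) should deliver the less soluble (S)-ionone derivative; no new stereocentre is formed.

Step 11
Reactants: 13 menthyl 2-{(2E,3E)-4-[(1S)-2,6,6-trimethylcyclohex-2-en-1-yl]but-3-en-2-ylidene}hydrazine-1-carboxylate
Product: 14 (S)-α-ionone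
Conditions: 10% aq. oxalic acid, pentane, 40 °C (two-phase)
Reagents that add atoms: water, O
Why: Acid-catalysed hydrolysis of the acylhydrazone, driven by extraction of the ketone into pentane, returns the enone, and the weak acid should neither epimerise the ring stereocentre nor move the ring alkene into conjugation.

Step 12
Reactants: 14 (S)-α-ionone
Product: 15 4-[(1S)-2,6,6-trimethylcyclohex-2-en-1-yl]butan-2-one
Conditions: Cu(OAc)2·H2O (5 mol%), 1,2-bis(diphenylphosphino)benzene (5 mol%), (EtO)2MeSiH (1.5 equiv), t-BuOH (1.5 equiv), toluene, rt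
Reagents that add atoms: none
Why: Copper hydride-catalysed conjugate reduction (1,4-hydride addition, then protonation of the copper enolate by t-BuOH) saturates only the enone C=C and leaves the isolated trisubstituted ring alkene and the adjacent stereocentre untouched.

Step 13
Reactants: 15 4-[(1S)-2,6,6-trimethylcyclohex-2-en-1-yl]butan-2-one
Product: 17 4-[(1S)-2,6,6-trimethylcyclohex-2-en-1-yl]but-1-yne, via enol phosphate 16 (not isolated)
Conditions: LiN(i-Pr)2 (1.1 equiv), THF, −78 °C; ClP(O)(OEt)2, −78 °C to rt; then LiN(i-Pr)2 (2.3 equiv), −78 °C to rt; aq. NH4Cl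
Reagents that add atoms: none
Why: Kinetic deprotonation at the methyl group, O-phosphorylation and base-induced elimination of the enol phosphate (the methyl ketone to terminal alkyne conversion) gives the alkyne with no change at the ring stereocentre.

Step 14
Reactants: 17 4-[(1S)-2,6,6-trimethylcyclohex-2-en-1-yl]but-1-yne
Product: 19 (1E)-1-iodo-2-methyl-4-[(1S)-2,6,6-trimethylcyclohex-2-en-1-yl]but-1-ene, via alkenylalane 18 (not isolated)
Conditions: AlMe3 (2.5 equiv), Cp2ZrCl2 (0.25 equiv), CH2Cl2, 0 °C to rt; then I2, THF, −30 to 0 °C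
Reagents that add atoms: trimethylaluminium, C[Al](C)C; iodine, II
Why: Zirconium-catalysed Negishi carboalumination adds methyl and aluminium syn across the terminal alkyne with aluminium at the terminal carbon, and iodinolysis with retention should give the E-iodoalkene as a single geometric isomer while the trisubstituted ring alkene stays inert.

Step 15
Reactants: 9 (2R)-2-ethenyl-2-methyl-6-(triisopropylsilyloxy)chroman; 19 (1E)-1-iodo-2-methyl-4-[(1S)-2,6,6-trimethylcyclohex-2-en-1-yl]but-1-ene
Product: 21 (2S)-2-methyl-2-{(3E)-4-methyl-6-[(1S)-2,6,6-trimethylcyclohex-2-en-1-yl]hex-3-en-1-yl}-6-(triisopropylsilyloxy)chroman, via B-alkyl-9-BBN adduct 20 (not isolated)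
Conditions: 9-BBN (1.5 equiv), THF, 0 °C to rt; then 19, PdCl2(dppf)·CH2Cl2 (5 mol%), AsPh3 (10 mol%), 3 M aq. K3PO4, THF/DMF, rt
Reagents that add atoms: none
Why: Anti-Markovnikov hydroboration of the monosubstituted vinyl group with 9-BBN followed by B-alkyl Suzuki–Miyaura coupling joins C2' to C3' with retention of the iodoalkene geometry, and neither stereocentre is touched (the descriptor at C2 changes from R to S only because the priorities change).

Step 16
Reactants: 21 (2S)-2-methyl-2-{(3E)-4-methyl-6-[(1S)-2,6,6-trimethylcyclohex-2-en-1-yl]hex-3-en-1-yl}-6-(triisopropylsilyloxy)chroman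
Product: 22 (2S)-2-methyl-2-{(3E)-4-methyl-6-[(1S)-2,6,6-trimethylcyclohex-2-en-1-yl]hex-3-en-1-yl}-6-(triisopropylsilyloxy)-2H-chromene
Conditions: DDQ (1.2 equiv), 1,4-dioxane, 60 °C, dark
Reagents that add atoms: none
Why: Quinone dehydrogenation, in which DDQ abstracts hydride from benzylic C4 (the cation being stabilised by the ring oxygen O1) and loss of a C3 proton gives the 2H-chromene, which cannot go on to a benzopyrylium ion because C2 is quaternary.

Step 17
Reactants: 22 (2S)-2-methyl-2-{(3E)-4-methyl-6-[(1S)-2,6,6-trimethylcyclohex-2-en-1-yl]hex-3-en-1-yl}-6-(triisopropylsilyloxy)-2H-chromene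
Product: 23 (2S)-2-methyl-2-{(3E)-4-methyl-6-[(1S)-2,6,6-trimethylcyclohex-2-en-1-yl]hex-3-en-1-yl}-2H-chromen-6-ol
Conditions: Bu4NF (1.1 equiv), AcOH (1.1 equiv), THF, 0 °C
Reagents that add atoms: none
Why: Fluoride-induced desilylation of the aryl silyl ether, buffered with acetic acid so that the air-sensitive phenoxide is protonated at once, should release the target without affecting the chromene or the alkenes.

**Compound list**

1 | 2,5-dihydroxybenzaldehyde | O=Cc1cc(O)ccc1O | starting material
2 | 2-hydroxy-5-(triisopropylsilyloxy)benzaldehyde | O=Cc1cc(O[Si](C(C)C)(C(C)C)C(C)C)ccc1O | intermediate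
3 | 2-formyl-4-(triisopropylsilyloxy)phenyl pivalate | CC(C)(C)C(=O)Oc1ccc(O[Si](C(C)C)(C(C)C)C(C)C)cc1C=O | intermediate
4 | 2-[(1E)-3-oxobut-1-en-1-yl]-4-(triisopropylsilyloxy)phenyl pivalate | CC(=O)/C=C/c1cc(O[Si](C(C)C)(C(C)C)C(C)C)ccc1OC(=O)C(C)(C)C | intermediate
5 | 2-(3-oxobutyl)-4-(triisopropylsilyloxy)phenyl pivalate | CC(=O)CCc1cc(O[Si](C(C)C)(C(C)C)C(C)C)ccc1OC(=O)C(C)(C)C | intermediate
6 | ethyl (2E)-3-methyl-5-[2-(pivaloyloxy)-5-(triisopropylsilyloxy)phenyl]pent-2-enoate | CCOC(=O)/C=C(\C)CCc1cc(O[Si](C(C)C)(C(C)C)C(C)C)ccc1OC(=O)C(C)(C)C | intermediate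
7 | 2-[(3E)-5-hydroxy-3-methylpent-3-en-1-yl]-4-(triisopropylsilyloxy)phenol | OC/C=C(\C)CCc1cc(O[Si](C(C)C)(C(C)C)C(C)C)ccc1O | intermediate
8 | (2E)-5-[2-hydroxy-5-(triisopropylsilyloxy)phenyl]-3-methylpent-2-en-1-yl methyl carbonate | COC(=O)OC/C=C(\C)CCc1cc(O[Si](C(C)C)(C(C)C)C(C)C)ccc1O | intermediate
9 | (2R)-2-ethenyl-2-methyl-6-(triisopropylsilyloxy)chroman | C=C[C@@]1(C)CCc2cc(O[Si](C(C)C)(C(C)C)C(C)C)ccc2O1 | intermediate
10 | menthyl chloroformate (one enantiomer; the structures of 10, 11 and 13 do not show the hand of the menthyl group) | CC1CCC(C(C1)OC(Cl)=O)C(C)C | starting material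
11 | menthyl carbazate | CC1CCC(C(C1)OC(=O)NN)C(C)C | intermediate
12 | racemic α-ionone, (3E)-4-(2,6,6-trimethylcyclohex-2-en-1-yl)but-3-en-2-one | CC1=CCCC(C)(C)C1/C=C/C(C)=O | starting material
13 | menthyl 2-{(2E,3E)-4-[(1S)-2,6,6-trimethylcyclohex-2-en-1-yl]but-3-en-2-ylidene}hydrazine-1-carboxylate | CC1CCC(C(C1)OC(=O)N/N=C(C)/C=C/[C@@H]2C(C)=CCCC2(C)C)C(C)C | intermediate
14 | (S)-α-ionone | CC1=CCCC(C)(C)[C@@H]1/C=C/C(C)=O | intermediate
15 | 4-[(1S)-2,6,6-trimethylcyclohex-2-en-1-yl]butan-2-one | CC1=CCCC(C)(C)[C@@H]1CCC(C)=O | intermediate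
16 | diethyl 4-[(1S)-2,6,6-trimethylcyclohex-2-en-1-yl]but-1-en-2-yl phosphate | CC1=CCCC(C)(C)[C@@H]1CCC(=C)OP(=O)(OCC)OCC | intermediate
17 | 4-[(1S)-2,6,6-trimethylcyclohex-2-en-1-yl]but-1-yne | CC1=CCCC(C)(C)[C@@H]1CCC#C | intermediate
18 | dimethyl{(1E)-2-methyl-4-[(1S)-2,6,6-trimethylcyclohex-2-en-1-yl]but-1-en-1-yl}alane | CC1=CCCC(C)(C)[C@@H]1CC/C(C)=C/[Al](C)C | intermediate
19 | (1E)-1-iodo-2-methyl-4-[(1S)-2,6,6-trimethylcyclohex-2-en-1-yl]but-1-ene | CC1=CCCC(C)(C)[C@@H]1CC/C(C)=C/I | intermediate
20 | 9-{2-[(2S)-2-methyl-6-(triisopropylsilyloxy)chroman-2-yl]ethyl}-9-borabicyclo[3.3.1]nonane | B1(C2CCCC1CCC2)CC[C@@]1(C)CCc2cc(O[Si](C(C)C)(C(C)C)C(C)C)ccc2O1 | intermediate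
21 | (2S)-2-methyl-2-{(3E)-4-methyl-6-[(1S)-2,6,6-trimethylcyclohex-2-en-1-yl]hex-3-en-1-yl}-6-(triisopropylsilyloxy)chroman | CC1=CCCC(C)(C)[C@@H]1CC/C(C)=C/CC[C@@]1(C)CCc2cc(O[Si](C(C)C)(C(C)C)C(C)C)ccc2O1 | intermediate
22 | (2S)-2-methyl-2-{(3E)-4-methyl-6-[(1S)-2,6,6-trimethylcyclohex-2-en-1-yl]hex-3-en-1-yl}-6-(triisopropylsilyloxy)-2H-chromene | CC1=CCCC(C)(C)[C@@H]1CC/C(C)=C/CC[C@@]1(C)C=Cc2cc(O[Si](C(C)C)(C(C)C)C(C)C)ccc2O1 | intermediate
23 | (2S)-2-methyl-2-{(3E)-4-methyl-6-[(1S)-2,6,6-trimethylcyclohex-2-en-1-yl]hex-3-en-1-yl}-2H-chromen-6-ol | CC1=CCCC(C)(C)[C@@H]1CC/C(C)=C/CC[C@@]1(C)C=Cc2cc(O)ccc2O1 | target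

**Step count**

Total: 17 steps. Longest linear sequence: 11 steps (steps 1–8 and 15–17, from 1). The ring A branch (steps 9–14) is 6 steps to 19.

**Three steps most likely to fail**

Step 8. The risk is insufficient facial discrimination at the E-configured allyl complex, either because ring closure competes with equilibration of the two complexes or because syn–anti isomerisation erodes the selectivity. The fallback keeps the same O1–C2 closure but changes the alkene geometry of the precursor, which is built by a stereodefined cross-coupling. It sets out from 3 and returns at 9. Aldehyde 3 would be methylenated (Ph3P=CH2, THF, −78 to 0 °C) to 2-ethenyl-4-(triisopropylsilyloxy)phenyl pivalate F1. But-2-yn-1-ol would be converted by NaAlH2(OCH2CH2OCH3)2 and then iodine into (2Z)-3-iodobut-2-en-1-ol F2. Hydroboration of F1 with 9-BBN would give 2-[2-(9-borabicyclo[3.3.1]nonan-9-yl)ethyl]-4-(triisopropylsilyloxy)phenyl pivalate F3, and Suzuki coupling with F2 (PdCl2(dppf)·CH2Cl2, aq. K3PO4) would give 2-[(3Z)-5-hydroxy-3-methylpent-3-en-1-yl]-4-(triisopropylsilyloxy)phenyl pivalate F4, its geometry fixed by the iodide. i-Bu2AlH would free the phenol to 2-[(3Z)-5-hydroxy-3-methylpent-3-en-1-yl]-4-(triisopropylsilyloxy)phenol F5, and methyl chloroformate with pyridine would give (2Z)-5-[2-hydroxy-5-(triisopropylsilyloxy)phenyl]-3-methylpent-2-en-1-yl methyl carbonate F6. Cyclisation of F6 under the conditions of step 8 is expected to give 9, the ligand enantiomer being chosen afresh for the (R)-chroman on the reasoning that inverting the alkene geometry inverts the face the ligand selects.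

Step 16. The risks are competing hydride abstraction at the allylic positions of the side chain and ring A, over-oxidation of the electron-rich arene, and thermal or photochemical electrocyclic opening of the chromene, which would erode C2. The fallback desaturates before the side chain is present and without a quinone oxidant. It sets out from 9 and returns at 22. Radical bromination of 9 (NBS, AIBN, PhCF3, reflux) at the only activated C–H position would give (2R)-4-bromo-2-ethenyl-2-methyl-6-(triisopropylsilyloxy)chroman F7, which is eliminated with DBU to (2S)-2-ethenyl-2-methyl-6-(triisopropylsilyloxy)-2H-chromene F8. 9-BBN should hydroborate the monosubstituted vinyl group far faster than the cis-disubstituted C3=C4 alkene, giving 9-{2-[(2S)-2-methyl-6-(triisopropylsilyloxy)-2H-chromen-2-yl]ethyl}-9-borabicyclo[3.3.1]nonane F9. Coupling F9 with 19 under the conditions of step 15 at room temperature gives 22.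

Step 10. The risk is poor discrimination between the diastereomeric hydrazones on crystallisation (solid solutions or oiling). The fallback replaces the covalent resolution by a physical one. It sets out from 12 and returns at 14. Racemic 12 would be separated by preparative enantioselective chromatography (supercritical CO2/methanol on an amylose tris(3,5-dimethylphenylcarbamate) phase) and the (S)-enantiomer collected directly as 14; this fallback makes no new compound (F0).

**Further compounds**

F1 | step 8 | 2-ethenyl-4-(triisopropylsilyloxy)phenyl pivalate | C=Cc1cc(O[Si](C(C)C)(C(C)C)C(C)C)ccc1OC(=O)C(C)(C)C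
F2 | step 8 | (2Z)-3-iodobut-2-en-1-ol | C/C(I)=C/CO
F3 | step 8 | 2-[2-(9-borabicyclo[3.3.1]nonan-9-yl)ethyl]-4-(triisopropylsilyloxy)phenyl pivalate | B1(C2CCCC1CCC2)CCc1cc(O[Si](C(C)C)(C(C)C)C(C)C)ccc1OC(=O)C(C)(C)C
F4 | step 8 | 2-[(3Z)-5-hydroxy-3-methylpent-3-en-1-yl]-4-(triisopropylsilyloxy)phenyl pivalate | OC/C=C(/C)CCc1cc(O[Si](C(C)C)(C(C)C)C(C)C)ccc1OC(=O)C(C)(C)C
F5 | step 8 | 2-[(3Z)-5-hydroxy-3-methylpent-3-en-1-yl]-4-(triisopropylsilyloxy)phenol | OC/C=C(/C)CCc1cc(O[Si](C(C)C)(C(C)C)C(C)C)ccc1O
F6 | step 8 | (2Z)-5-[2-hydroxy-5-(triisopropylsilyloxy)phenyl]-3-methylpent-2-en-1-yl methyl carbonate | COC(=O)OC/C=C(/C)CCc1cc(O[Si](C(C)C)(C(C)C)C(C)C)ccc1O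
F7 | step 16 | (2R)-4-bromo-2-ethenyl-2-methyl-6-(triisopropylsilyloxy)chroman, mixture at C4 | C=C[C@@]1(C)CC(Br)c2cc(O[Si](C(C)C)(C(C)C)C(C)C)ccc2O1
F8 | step 16 | (2S)-2-ethenyl-2-methyl-6-(triisopropylsilyloxy)-2H-chromene | C=C[C@@]1(C)C=Cc2cc(O[Si](C(C)C)(C(C)C)C(C)C)ccc2O1
F9 | step 16 | 9-{2-[(2S)-2-methyl-6-(triisopropylsilyloxy)-2H-chromen-2-yl]ethyl}-9-borabicyclo[3.3.1]nonane | B1(C2CCCC1CCC2)CC[C@@]1(C)C=Cc2cc(O[Si](C(C)C)(C(C)C)C(C)C)ccc2O1
F0 | step 10 | none | none
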